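**Plan**

1. Retrosynthesis: remove the C8 ester (acylation) and the C4–C5 oxirane (epoxidation of a (4Z)-alkene directed by O6), change isopropyl into isopropenyl, then cut C6–C7 of the ten-membered ring as a [2,3]-Wittig retron. This leads to a 13-membered diallylic ether, which is cut at O–C12 (Williamson), C7=C11 (Wittig olefination), C8–O (α-aminoxylation) and C8–C9 (alkylation), back to nerol.
2. Enabling feature: C6 is a secondary carbinol between C5 (the oxirane is a masked alkene, so C6–H is allylic and α to oxygen) and C7, which carries a three-carbon branch. C6(OH)–C7–C11(=C12) is therefore a homoallylic alcohol, and C6 and C12 can hang on one oxygen in a 1-oxacyclotrideca-3,7,11-triene.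
3. Forward order: nerol (C1–C6, C9, C10, both ring methyls, 4Z) → C9 bromide → C8/C7 from acetonitrile → O8 and C11–C13 → 13-membered ether (step 11) → ten-membered carbocycle by ring contraction (step 12) → oxirane (step 17).
4. Helpers: the ether ring disappears in the key step (its oxygen stays as O6), the isopropenyl group is hydrogenated, and TES (O8) and TBS (O6) come off in turn so that only O8 is acylated.
5. Stereochemistry: C8 from D-proline catalysis; C7 and C6 from C8 in the ring contraction; C4/C5 from the C6 hydroxyl in the vanadium epoxidation; 4Z from nerol; 1(10)E from the SeO2 oxidation.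

Key step: step 12

Remark: in the given structure C3 and C6 lie on the same side of the oxirane, so the epoxide is treated as the oxide of a (4Z)-alkene. Ring compounds carry germacrane numbers (C1=C10 alkene, C4–C5 oxirane, C6 carbinol, C7 isopropyl carbon, C8 acyloxy carbon).

**Route**

Step 1
Reactants: 1 nerol ((2Z)-3,7-dimethylocta-2,6-dien-1-ol)
Product: 2 neryl 4-methoxybenzyl ether
Conditions: NaH, 4-methoxybenzyl chloride, n-Bu4NI (cat.), THF/DMF, 0 °C to rt
Reagents that add atoms: 4-methoxybenzyl chloride, COc1ccc(CCl)cc1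
Why: Williamson etherification of the primary allylic alkoxide masks the future O6 with a group that later leaves under neutral oxidative conditions, and the (Z)-alkene that becomes C4=C5 is untouched.

Step 2
Reactants: 2 neryl 4-methoxybenzyl ether
Product: 3 (2E,6Z)-8-(4-methoxybenzyloxy)-2,6-dimethylocta-2,6-dien-1-ol
Conditions: SeO2 (cat.), t-BuOOH, salicylic acid (cat.), CH2Cl2, 0 °C to rt
Reagents that add atoms: tert-butyl hydroperoxide, CC(C)(C)OO (its oxygen is relayed by catalytic selenium dioxide, O=[Se]=O)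
Why: Selenium dioxide allylic oxidation (ene reaction, then [2,3]-shift) should hydroxylate the (E)-methyl group of the more electron-rich distal alkene, which functionalises the future C9 and leaves C1=C10 with E geometry.

Step 3
Reactants: 3 (2E,6Z)-8-(4-methoxybenzyloxy)-2,6-dimethylocta-2,6-dien-1-ol
Product: 4 (2E,6Z)-1-bromo-8-(4-methoxybenzyloxy)-2,6-dimethylocta-2,6-diene
Conditions: CBr4, PPh3, CH2Cl2, 0 °C
Reagents that add atoms: carbon tetrabromide, BrC(Br)(Br)Br
Why: Appel bromination converts the primary allylic alcohol into the bromide by SN2 displacement of the alkoxyphosphonium group, without allylic transposition at 0 °C and without touching the ether or the alkenes.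

Step 4
Reactants: 4 (2E,6Z)-1-bromo-8-(4-methoxybenzyloxy)-2,6-dimethylocta-2,6-diene; 5 acetonitrile
Product: 6 (4E,8Z)-10-(4-methoxybenzyloxy)-4,8-dimethyldeca-4,8-dienenitrile
Conditions: MeCN (3 equiv), n-BuLi, THF, −78 °C; then 4, −78 to −30 °C
Reagents that add atoms: none
Why: SN2 alkylation of lithioacetonitrile by the primary allylic bromide adds C8 and C7; excess anion suppresses dialkylation.

Step 5
Reactants: 6 (4E,8Z)-10-(4-methoxybenzyloxy)-4,8-dimethyldeca-4,8-dienenitrile
Product: 8 (4E,8Z)-10-(4-methoxybenzyloxy)-4,8-dimethyldeca-4,8-dienal, via aluminium aldimine 7 (not isolated)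
Conditions: i-Bu2AlH, CH2Cl2, −78 °C; then aq. potassium sodium tartrate, pH 4–5 buffer, rt
Reagents that add atoms: water, O
Why: i-Bu2AlH adds one hydride to the nitrile and stops at the N-aluminated aldimine, whose hydrolysis on work-up releases the aldehyde (future C7) while the ether and alkenes are inert.

Step 6
Reactants: 8 (4E,8Z)-10-(4-methoxybenzyloxy)-4,8-dimethyldeca-4,8-dienal; 9 ethyl 2-(triphenylphosphoranylidene)propanoate
Product: 12 ethyl (2E,4S,6E,10Z)-4-hydroxy-12-(4-methoxybenzyloxy)-2,6,10-trimethyldodeca-2,6,10-trienoate, via anilinooxy aldehyde 10 (not isolated), via anilinooxy enoate 11 (not isolated)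
Conditions: D-proline (20 mol%), PhNO, DMSO, rt; then 9, CH2Cl2, 0 °C to rt; then Zn, AcOH, EtOH, rt
Reagents that add atoms: nitrosobenzene, O=Nc1ccccc1
Why: Proline-catalysed α-aminoxylation sets C8 (the carboxylic acid of D-proline directs nitrosobenzene to one face of the (E)-enamine, which should give the 2S aldehyde), the non-basic stabilised Wittig ylide then builds the (E)-C7=C11 alkene without racemisation, and zinc cleaves the weak N–O bond.

Step 7
Reactants: 12 ethyl (2E,4S,6E,10Z)-4-hydroxy-12-(4-methoxybenzyloxy)-2,6,10-trimethyldodeca-2,6,10-trienoate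
Product: 13 ethyl (2E,4S,6E,10Z)-12-(4-methoxybenzyloxy)-2,6,10-trimethyl-4-(triethylsilyloxy)dodeca-2,6,10-trienoate
Conditions: Et3SiCl, imidazole, DMAP (cat.), CH2Cl2, 0 °C
Reagents that add atoms: chlorotriethylsilane, CC[Si](Cl)(CC)CC
Why: Silylation gives a C8 ether that tolerates hydride, alkoxide and alkyllithium reagents (unlike a benzylic ether it has no acidic α-hydrogen) and can later be removed in the presence of a TBS ether.

Step 8
Reactants: 13 ethyl (2E,4S,6E,10Z)-12-(4-methoxybenzyloxy)-2,6,10-trimethyl-4-(triethylsilyloxy)dodeca-2,6,10-trienoate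
Product: 14 (2E,4S,6E,10Z)-12-(4-methoxybenzyloxy)-2,6,10-trimethyl-4-(triethylsilyloxy)dodeca-2,6,10-trien-1-ol
Conditions: i-Bu2AlH (2.5 equiv), CH2Cl2, −78 °C; aq. potassium sodium tartrate
Reagents that add atoms: none
Why: i-Bu2AlH reduces the conjugated ester in the 1,2-sense to the (E)-allylic alcohol at the future C12, and the silyl and benzyl ethers are stable at −78 °C.

Step 9
Reactants: 14 (2E,4S,6E,10Z)-12-(4-methoxybenzyloxy)-2,6,10-trimethyl-4-(triethylsilyloxy)dodeca-2,6,10-trien-1-ol
Product: 15 (2E,4S,6E,10Z)-1-chloro-12-(4-methoxybenzyloxy)-2,6,10-trimethyl-4-(triethylsilyloxy)dodeca-2,6,10-triene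
Conditions: N-chlorosuccinimide, Me2S, CH2Cl2, −20 to 0 °C
Reagents that add atoms: N-chlorosuccinimide, O=C1CCC(=O)N1Cl
Why: Corey–Kim chlorination (alkoxysulfonium salt, then SN2 by chloride) converts the primary allylic alcohol into the chloride without allylic transposition under non-acidic conditions that spare the TES ether.

Step 10
Reactants: 15 (2E,4S,6E,10Z)-1-chloro-12-(4-methoxybenzyloxy)-2,6,10-trimethyl-4-(triethylsilyloxy)dodeca-2,6,10-triene
Product: 16 (2Z,6E,9S,10E)-12-chloro-3,7,11-trimethyl-9-(triethylsilyloxy)dodeca-2,6,10-trien-1-ol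
Conditions: DDQ, CH2Cl2/pH 7 phosphate buffer, 0 °C
Reagents that add atoms: none
Why: Oxidative cleavage of the 4-methoxybenzyl ether by DDQ (hydride abstraction, then hydrolysis of the oxocarbenium ion) frees O6 under buffered conditions that leave the allylic chloride, the TES ether and the alkenes intact.

Step 11
Reactants: 16 (2Z,6E,9S,10E)-12-chloro-3,7,11-trimethyl-9-(triethylsilyloxy)dodeca-2,6,10-trien-1-ol
Product: 17 (3Z,7E,10S,11E)-4,8,12-trimethyl-10-(triethylsilyloxy)-1-oxacyclotrideca-3,7,11-triene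
Conditions: NaH, n-Bu4NI (cat.), THF, 50 °C, syringe-pump addition of 16 (final 0.003 M)
Reagents that add atoms: none
Why: Intramolecular Williamson etherification: slow addition keeps the alkoxide dilute, so SN2 attack of O6 on the primary allylic chloride at C12 should close the 13-membered ether in preference to oligomerisation, helped by the three alkenes that limit the freedom of the chain.

Step 12
Reactants: 17 (3Z,7E,10S,11E)-4,8,12-trimethyl-10-(triethylsilyloxy)-1-oxacyclotrideca-3,7,11-triene
Product: 19 (1(10)E,4Z,6R,7R,8S)-6-(tert-butyldimethylsilyloxy)-8-(triethylsilyloxy)germacra-1(10),4,11-triene, via lithium alkoxide 18 (not isolated)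
Conditions: n-BuLi (1.2 equiv), THF, −78 °C; then t-BuMe2SiOTf, −78 to −40 °C
Reagents that add atoms: tert-butyldimethylsilyl trifluoromethanesulfonate, CC(C)(C)[Si](C)(C)OS(=O)(=O)C(F)(F)F
Why: n-BuLi removes a C6 proton (α to oxygen and allylic to C4=C5), and the α-oxy allyllithium undergoes a concerted [2,3]-sigmatropic (Wittig) shift through a five-membered envelope C6–O–C12–C11=C7 that forms C6–C7, breaks O–C12 and moves the alkene to C11=C12; the alkoxide is then silylated in the same flask. The closest known reaction type is the transannular [2,3]-Wittig ring contraction of 13-membered diallylic ethers to ten-membered carbocycles. The ten-membered ring closes by transannular attack across the temporary 13-membered ether (ring contraction, suprafacial on the allyl unit), and the ether oxygen ends as O6. C7 is controlled by C8: 1,3-allylic strain with the C11 methyl group holds C8–H in the alkene plane, ring carbon C9 then lies on the inner face and the silyloxy group on the outer face, so C6 should bond to C7 anti to the C8–O bond. C6 is controlled by the envelope, in which O and C11 are eclipsed about the forming bond and the C5 vinyl group takes the exo position away from C8, which should give the 6,7-trans (anti) arrangement. The step needs deprotonation at C6 instead of C12, favoured because C6–H2 adjoins an unsubstituted vinylic CH whereas C12–H2 adjoins the fully substituted C11; −78 °C is chosen to suppress the [1,2]-shift, loss of silanolate and silyl transfer between the two oxygens.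

Step 13
Reactants: 19 (1(10)E,4Z,6R,7R,8S)-6-(tert-butyldimethylsilyloxy)-8-(triethylsilyloxy)germacra-1(10),4,11-triene
Product: 20 (1(10)E,4Z,6R,7R,8S)-6-(tert-butyldimethylsilyloxy)-8-(triethylsilyloxy)germacra-1(10),4-diene
Conditions: H2 (1–3 atm), RhCl(PPh3)3 (cat.), benzene, rt
Reagents that add atoms: none
Why: RhCl(PPh3)3 hydrogenates the 1,1-disubstituted C11=C12 alkene far faster than the two trisubstituted ring alkenes, so the isopropenyl helper becomes isopropyl without a new stereocentre and without hydrogenolysis of the allylic silyl ether.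

Step 14
Reactants: 20 (1(10)E,4Z,6R,7R,8S)-6-(tert-butyldimethylsilyloxy)-8-(triethylsilyloxy)germacra-1(10),4-diene
Product: 21 (1(10)E,4Z,6R,7R,8S)-6-(tert-butyldimethylsilyloxy)germacra-1(10),4-dien-8-ol
Conditions: HF·pyridine, pyridine, THF, 0 °C
Reagents that add atoms: none
Why: Buffered HF·pyridine cleaves the triethylsilyl ether much faster than the bulkier tert-butyldimethylsilyl ether, which frees only O8 and avoids the protic acid that could trigger transannular cyclisation of the 1(10),4-diene.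

Step 15
Reactants: 21 (1(10)E,4Z,6R,7R,8S)-6-(tert-butyldimethylsilyloxy)germacra-1(10),4-dien-8-ol; 22 3,4,5-trimethoxybenzoyl chloride
Product: 23 (1(10)E,4Z,6R,7R,8S)-6-(tert-butyldimethylsilyloxy)germacra-1(10),4-dien-8-yl 3,4,5-trimethoxybenzoate
Conditions: Et3N, DMAP, CH2Cl2, rt to 40 °C
Reagents that add atoms: none
Why: DMAP-catalysed acylation (acylpyridinium intermediate) esterifies the hindered secondary C8 alcohol, the only free hydroxyl in 21, with retention.

Step 16
Reactants: 23 (1(10)E,4Z,6R,7R,8S)-6-(tert-butyldimethylsilyloxy)germacra-1(10),4-dien-8-yl 3,4,5-trimethoxybenzoate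
Product: 24 (1(10)E,4Z,6R,7S,8S)-6-hydroxygermacra-1(10),4-dien-8-yl 3,4,5-trimethoxybenzoate
Conditions: n-Bu4NF, AcOH (1:1), THF, rt to 40 °C
Reagents that add atoms: none
Why: Fluoride removes the TBS group, and the acetic acid buffer keeps O6 protonated so that 1,3-acyl migration from O8 to O6 and ester cleavage are avoided.

Step 17
Reactants: 24 (1(10)E,4Z,6R,7S,8S)-6-hydroxygermacra-1(10),4-dien-8-yl 3,4,5-trimethoxybenzoate
Product: 25 (1(10)E,4S,5R,6S,7S,8S)-4,5-epoxy-6-hydroxygermacr-1(10)-en-8-yl 3,4,5-trimethoxybenzoate (target)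
Conditions: VO(acac)2 (5 mol%), t-BuOOH (anhydrous), CH2Cl2, 0 °C
Reagents that add atoms: tert-butyl hydroperoxide, CC(C)(C)OO
Why: Hydroxyl-directed epoxidation (the vanadate ester of O6 delivers the peroxide oxygen intramolecularly) is chemoselective for the allylic C4=C5 alkene over C1=C10 and stereospecific for the (Z)-alkene (cis oxirane); 1,3-allylic strain between the C3 methylene, which is cis to C6, and the C6 substituents holds C6–H in the alkene plane, so oxygen should arrive on the outer face that carries the hydroxyl and give the threo epoxy alcohol (4S,5R).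

**Compound list**

1 | nerol, (2Z)-3,7-dimethylocta-2,6-dien-1-ol | OC/C=C(C)\CCC=C(C)C | starting material
2 | neryl 4-methoxybenzyl ether, 1-methoxy-4-{[(2Z)-3,7-dimethylocta-2,6-dien-1-yl]oxymethyl}benzene | COc1ccc(COC/C=C(C)\CCC=C(C)C)cc1 | intermediate
3 | (2E,6Z)-8-(4-methoxybenzyloxy)-2,6-dimethylocta-2,6-dien-1-ol | COc1ccc(COC/C=C(C)\CC/C=C(C)/CO)cc1 | intermediate
4 | (2E,6Z)-1-bromo-8-(4-methoxybenzyloxy)-2,6-dimethylocta-2,6-diene | COc1ccc(COC/C=C(C)\CC/C=C(C)/CBr)cc1 | intermediate
5 | acetonitrile | CC#N | starting material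
6 | (4E,8Z)-10-(4-methoxybenzyloxy)-4,8-dimethyldeca-4,8-dienenitrile | COc1ccc(COC/C=C(C)\CC/C=C(C)/CCC#N)cc1 | intermediate
7 | N-(diisobutylalumino) aldimine of 8 | COc1ccc(COC/C=C(C)\CC/C=C(C)/CCC=N[Al](CC(C)C)CC(C)C)cc1 | intermediate (not isolated)
8 | (4E,8Z)-10-(4-methoxybenzyloxy)-4,8-dimethyldeca-4,8-dienal | COc1ccc(COC/C=C(C)\CC/C=C(C)/CCC=O)cc1 | intermediate
9 | ethyl 2-(triphenylphosphoranylidene)propanoate | CCOC(=O)C(C)=P(c1ccccc1)(c1ccccc1)c1ccccc1 | starting material
10 | (2S,4E,8Z)-2-(anilinooxy)-10-(4-methoxybenzyloxy)-4,8-dimethyldeca-4,8-dienal | COc1ccc(COC/C=C(C)\CC/C=C(C)/C[C@H](ONc2ccccc2)C=O)cc1 | intermediate (not isolated)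
11 | ethyl (2E,4S,6E,10Z)-4-(anilinooxy)-12-(4-methoxybenzyloxy)-2,6,10-trimethyldodeca-2,6,10-trienoate | COc1ccc(COC/C=C(C)\CC/C=C(C)/C[C@H](ONc2ccccc2)/C=C(C)/C(=O)OCC)cc1 | intermediate (not isolated)
12 | ethyl (2E,4S,6E,10Z)-4-hydroxy-12-(4-methoxybenzyloxy)-2,6,10-trimethyldodeca-2,6,10-trienoate | COc1ccc(COC/C=C(C)\CC/C=C(C)/C[C@H](O)/C=C(C)/C(=O)OCC)cc1 | intermediate
13 | ethyl (2E,4S,6E,10Z)-12-(4-methoxybenzyloxy)-2,6,10-trimethyl-4-(triethylsilyloxy)dodeca-2,6,10-trienoate | COc1ccc(COC/C=C(C)\CC/C=C(C)/C[C@H](O[Si](CC)(CC)CC)/C=C(C)/C(=O)OCC)cc1 | intermediate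
14 | (2E,4S,6E,10Z)-12-(4-methoxybenzyloxy)-2,6,10-trimethyl-4-(triethylsilyloxy)dodeca-2,6,10-trien-1-ol | COc1ccc(COC/C=C(C)\CC/C=C(C)/C[C@H](O[Si](CC)(CC)CC)/C=C(C)/CO)cc1 | intermediate
15 | (2E,4S,6E,10Z)-1-chloro-12-(4-methoxybenzyloxy)-2,6,10-trimethyl-4-(triethylsilyloxy)dodeca-2,6,10-triene | COc1ccc(COC/C=C(C)\CC/C=C(C)/C[C@H](O[Si](CC)(CC)CC)/C=C(C)/CCl)cc1 | intermediate
16 | (2Z,6E,9S,10E)-12-chloro-3,7,11-trimethyl-9-(triethylsilyloxy)dodeca-2,6,10-trien-1-ol | OC/C=C(C)\CC/C=C(C)/C[C@H](O[Si](CC)(CC)CC)/C=C(C)/CCl | intermediate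
17 | (3Z,7E,10S,11E)-4,8,12-trimethyl-10-(triethylsilyloxy)-1-oxacyclotrideca-3,7,11-triene | O1C/C=C(C)\CC/C=C(C)/C[C@H](O[Si](CC)(CC)CC)/C=C(C)/C1 | intermediate
18 | lithium (1(10)E,4Z)-8-(triethylsilyloxy)germacra-1(10),4,11-trien-6-olate, C6, C7 and C8 configured as in 19 | CC[Si](CC)(CC)O[C@H]1C/C(C)=C/CC/C(C)=C\[C@@H]([O-])[C@@H]1C(C)=C.[Li+] | intermediate (not isolated)
19 | (1(10)E,4Z,6R,7R,8S)-6-(tert-butyldimethylsilyloxy)-8-(triethylsilyloxy)germacra-1(10),4,11-triene | CC[Si](CC)(CC)O[C@H]1C/C(C)=C/CC/C(C)=C\[C@@H](O[Si](C)(C)C(C)(C)C)[C@@H]1C(C)=C | intermediate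
20 | (1(10)E,4Z,6R,7R,8S)-6-(tert-butyldimethylsilyloxy)-8-(triethylsilyloxy)germacra-1(10),4-diene | CC[Si](CC)(CC)O[C@H]1C/C(C)=C/CC/C(C)=C\[C@@H](O[Si](C)(C)C(C)(C)C)[C@@H]1C(C)C | intermediate
21 | (1(10)E,4Z,6R,7R,8S)-6-(tert-butyldimethylsilyloxy)germacra-1(10),4-dien-8-ol | O[C@H]1C/C(C)=C/CC/C(C)=C\[C@@H](O[Si](C)(C)C(C)(C)C)[C@@H]1C(C)C | intermediate
22 | 3,4,5-trimethoxybenzoyl chloride | COc1cc(C(=O)Cl)cc(OC)c1OC | starting material
23 | (1(10)E,4Z,6R,7R,8S)-6-(tert-butyldimethylsilyloxy)germacra-1(10),4-dien-8-yl 3,4,5-trimethoxybenzoate | COc1cc(C(=O)O[C@H]2C/C(C)=C/CC/C(C)=C\[C@@H](O[Si](C)(C)C(C)(C)C)[C@@H]2C(C)C)cc(OC)c1OC | intermediate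
24 | (1(10)E,4Z,6R,7S,8S)-6-hydroxygermacra-1(10),4-dien-8-yl 3,4,5-trimethoxybenzoate | COc1cc(C(=O)O[C@H]2C/C(C)=C/CC/C(C)=C\[C@@H](O)[C@@H]2C(C)C)cc(OC)c1OC | intermediate
25 | (1(10)E,4S,5R,6S,7S,8S)-4,5-epoxy-6-hydroxygermacr-1(10)-en-8-yl 3,4,5-trimethoxybenzoate (cis oxirane) | COc1cc(C(=O)O[C@H]2C/C(C)=C/CC[C@]3(C)O[C@@H]3[C@@H](O)[C@@H]2C(C)C)cc(OC)c1OC | target

**Totals and risks**

Total step count: 17. Longest linear sequence: 17 steps (from nerol 1; compounds 5, 9 and 22 are used as purchased).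

Steps most likely to fail:

1. Step 12. Deprotonation may occur at C12 instead of C6 (followed by 1,4-loss of silanolate or by the alternative shift onto C4), or the facial selectivity at C7 may be poor. Fallback: set out from 16 and close the C6–C7 bond by carbonyl allylation instead of a sigmatropic shift. MnO2 (CH2Cl2, rt) would oxidise the (Z)-allylic alcohol to the chloro enal F1. CrCl2 (THF, high dilution, rt; Nozaki–Hiyama allylation through a chair-like six-membered transition state of the (E)-allylchromium species, which gives the same 6,7-anti relation) would give the ring alcohol F2. Silylation (t-BuMe2SiOTf, 2,6-lutidine, CH2Cl2, −78 °C) comes back to the route at 19.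

2. Step 17. The ring conformation may override the directing effect and give poor facial selectivity, or the Lewis-acidic catalyst may induce transannular cyclisation of the epoxy alkene. Fallback: set the oxirane by reagent control before the ring is closed, starting from 16.
   - Sharpless asymmetric epoxidation (Ti(Oi-Pr)4, D-(−)-diethyl tartrate, t-BuOOH, CH2Cl2, −20 °C) would give the epoxy alcohol F3.
   - Oxidation (TEMPO cat., PhI(OAc)2, CH2Cl2) would give the epoxy aldehyde F4.
   - Umpolung allylation (Pd(PPh3)4 cat., Et2Zn, THF, high dilution) would close C6–C7; the allylzinc species adds to the aldehyde with zinc held between the aldehyde and oxirane oxygens, which should favour the threo epoxy alcohol, the epoxy ring alcohol F5.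
   - H2 with RhCl(PPh3)3 would give the isopropyl compound F6.
   - n-Bu4NF/AcOH (THF, 0 °C) would give the epoxy diol F7.
   - Acylation with 22 (1 equiv, DMAP, Et3N, CH2Cl2, −20 °C) at O8 comes back to the route at 25. O8 should react first because O6 is flanked by the oxirane and C7 and is hydrogen-bonded to the oxirane oxygen; this selectivity is the weak point of the fallback.

3. Step 11. Intermolecular etherification (oligomers) or loss of the allylic chloride by elimination may compete with ring closure. Fallback: form the same C12–O6 bond by palladium-catalysed allylic etherification instead of SN2 displacement, starting from 14. Boc2O/DMAP (CH2Cl2) would give the allylic carbonate F8. DDQ (CH2Cl2/pH 7 buffer) would give the hydroxy carbonate F9. Pd(PPh3)4 (cat., THF, 50 °C, high dilution) would ionise the carbonate; the alkoxide formed on loss of CO2 and tert-butoxide should attack the less hindered CH2 terminus of the allyl complex, with the E alkene kept through the syn allyl complex. This comes back to the route at 17.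

**Further compounds**

F1 | step 12 | (2Z,6E,9S,10E)-12-chloro-3,7,11-trimethyl-9-(triethylsilyloxy)dodeca-2,6,10-trienal | O=C/C=C(C)\CC/C=C(C)/C[C@H](O[Si](CC)(CC)CC)/C=C(C)/CCl
F2 | step 12 | (1(10)E,4Z,6R,7S,8S)-8-(triethylsilyloxy)germacra-1(10),4,11-trien-6-ol | CC[Si](CC)(CC)O[C@H]1C/C(C)=C/CC/C(C)=C\[C@@H](O)[C@@H]1C(C)=C
F3 | step 17 | [(2R,3S)-3-[(3E,6S,7E)-9-chloro-4,8-dimethyl-6-(triethylsilyloxy)nona-3,7-dien-1-yl]-3-methyloxiran-2-yl]methanol | OC[C@H]1O[C@@]1(C)CC/C=C(C)/C[C@H](O[Si](CC)(CC)CC)/C=C(C)/CCl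
F4 | step 17 | (2S,3S)-3-[(3E,6S,7E)-9-chloro-4,8-dimethyl-6-(triethylsilyloxy)nona-3,7-dien-1-yl]-3-methyloxirane-2-carbaldehyde | O=C[C@H]1O[C@@]1(C)CC/C=C(C)/C[C@H](O[Si](CC)(CC)CC)/C=C(C)/CCl
F5 | step 17 | (1(10)E,4S,5R,6S,7S,8S)-4,5-epoxy-8-(triethylsilyloxy)germacra-1(10),11-dien-6-ol | CC[Si](CC)(CC)O[C@H]1C/C(C)=C/CC[C@]2(C)O[C@@H]2[C@@H](O)[C@@H]1C(C)=C
F6 | step 17 | (1(10)E,4S,5R,6S,7S,8S)-4,5-epoxy-8-(triethylsilyloxy)germacr-1(10)-en-6-ol | CC[Si](CC)(CC)O[C@H]1C/C(C)=C/CC[C@]2(C)O[C@@H]2[C@@H](O)[C@@H]1C(C)C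
F7 | step 17 | (1(10)E,4S,5R,6S,7R,8S)-4,5-epoxygermacr-1(10)-ene-6,8-diol | O[C@H]1C/C(C)=C/CC[C@]2(C)O[C@@H]2[C@@H](O)[C@@H]1C(C)C
F8 | step 11 | tert-butyl (2E,4S,6E,10Z)-12-(4-methoxybenzyloxy)-2,6,10-trimethyl-4-(triethylsilyloxy)dodeca-2,6,10-trien-1-yl carbonate | COc1ccc(COC/C=C(C)\CC/C=C(C)/C[C@H](O[Si](CC)(CC)CC)/C=C(C)/COC(=O)OC(C)(C)C)cc1
F9 | step 11 | tert-butyl (2E,4S,6E,10Z)-12-hydroxy-2,6,10-trimethyl-4-(triethylsilyloxy)dodeca-2,6,10-trien-1-yl carbonate | OC/C=C(C)\CC/C=C(C)/C[C@H](O[Si](CC)(CC)CC)/C=C(C)/COC(=O)OC(C)(C)C
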